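**Retrosynthetic overview**

- The target comes from a C6 dimethyl acetal and a C15 ketone (chelation-controlled reduction, then acetal hydrolysis); the 16-methylene comes from α-methylenation of a 17-nor-15-ketone.
- Ring D: C13–C16 aldol closure of an 8-acetyl-cyclohexan-13-one.
- Ring C: formal [4+2] annulation on a C8=C9 alkylidene β-keto lactone with a four-carbon β-keto radical/α-chloro ketone unit (C9–C11 radical addition, then C8–C14 enolate alkylation).
- Ring B (7,20-lactone): quaternary C10 by Michael addition of a 10-formyl ketone to methyl acrylate, aldehyde reduction/lactonisation, C8 acetylation, dehydrogenation.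
- Ring A: organocatalytic desymmetrising nitro-Michael addition to 4,4-dimethylcyclohexadienone (sets C5), Nef reaction to the protected aldehyde; ring order A → B → C → D.

Assumption: 4,4-dimethylcyclohexa-2,5-dien-1-one (1) is taken as a commercial compound; carbon numbers C1–C20 below are those of the ent-kaurane skeleton.

**Step 1**
Reactants: 1 4,4-dimethylcyclohexa-2,5-dien-1-one; 2 nitromethane
Product: 3 (S)-4,4-dimethyl-5-(nitromethyl)cyclohex-2-en-1-one
Conditions: 9-amino-9-deoxy-epi-quinine or 9-amino-9-deoxy-epi-quinidine (20 mol %; pseudo-enantiomer chosen for the configuration of 3), PhCO2H (40 mol %), MeNO2 (5 equiv), toluene, rt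
Reagents that add atoms: none
Why: Iminium-catalysed asymmetric nitro-Michael addition used as a desymmetrisation: the primary amine forms the dienone iminium ion and the quinuclidinium-bound nitronate is delivered to one β-carbon on one face, which sets C5 as S (one calibration run settles which pseudo-enantiomer is used), and the more hindered product enone resists a second addition.

**Step 2**
Reactants: 3 (S)-4,4-dimethyl-5-(nitromethyl)cyclohex-2-en-1-one
Product: 5 (S)-5-(dimethoxymethyl)-4,4-dimethylcyclohex-2-en-1-one, via sodium nitronate 4 (not isolated)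
Conditions: NaOMe, MeOH, 0 °C; then into H2SO4/MeOH, −35 → 0 °C
Reagents that add atoms: methanol, CO
Why: Nef reaction run in methanol: the nitronate is C-protonated in strong acid and solvolysed to the aldehyde, which is caught as its dimethyl acetal; C5 has no adjacent carbonyl and the nitronate cannot leave by retro-Michael reaction, so the stereocentre is untouched.

**Step 3**
Reactants: 5 (S)-5-(dimethoxymethyl)-4,4-dimethylcyclohex-2-en-1-one
Product: 6 (5R,6Z)-5-(dimethoxymethyl)-6-(hydroxymethylidene)-4,4-dimethylcyclohex-2-en-1-one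
Conditions: NaH (2.2 equiv), HCO2Et, THF, 0 °C → rt; AcOH
Reagents that add atoms: ethyl formate, CCOC=O
Why: Claisen formylation at C10, the only enolisable position (C2 is vinylic, C4 quaternary), gives the chelated hydroxymethylene ketone that carries the future C20.

**Step 4**
Reactants: 6 (5R,6Z)-5-(dimethoxymethyl)-6-(hydroxymethylidene)-4,4-dimethylcyclohex-2-en-1-one; 7 methyl acrylate
Product: 8 methyl 3-[(1S,6R)-6-(dimethoxymethyl)-1-formyl-5,5-dimethyl-2-oxocyclohex-3-en-1-yl]propanoate
Conditions: DBU (10 mol %), MeCN, 0 °C → rt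
Reagents that add atoms: none
Why: Base-catalysed Michael addition of the β-keto aldehyde: the acrylate approaches the planar C10 anti to the neighbouring C5 dimethoxymethyl group, so the new C10–C9 bond is trans to C6 and the formyl group (C20) is cis to it, as in the target.

**Step 5**
Reactants: 8 methyl 3-[(1S,6R)-6-(dimethoxymethyl)-1-formyl-5,5-dimethyl-2-oxocyclohex-3-en-1-yl]propanoate
Product: 10 (6S,11R)-11-(dimethoxymethyl)-10,10-dimethyl-2-oxaspiro[5.5]undec-8-ene-3,7-dione, via hydroxy ester 9 (not isolated)
Conditions: NaBH4, MeOH/CH2Cl2, −78 → 0 °C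
Reagents that add atoms: none
Why: Chemoselective borohydride reduction of the aldehyde (the neopentyl, conjugated C1 ketone is much slower at low temperature) followed by spontaneous 6-exo lactonisation of the alkoxide onto the methyl ester, helped by the quaternary C10; no stereocentre is touched.

**Step 6**
Reactants: 10 (6S,11R)-11-(dimethoxymethyl)-10,10-dimethyl-2-oxaspiro[5.5]undec-8-ene-3,7-dione
Product: 11 (6S,11R)-4-acetyl-11-(dimethoxymethyl)-10,10-dimethyl-2-oxaspiro[5.5]undec-8-ene-3,7-dione (C4 epimers and enol)
Conditions: LiN(iPr)2, THF, −78 °C; MeC(O)N(OMe)Me, −78 → −20 °C; AcOH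
Reagents that add atoms: N-methoxy-N-methylacetamide, CC(=O)N(C)OC
Why: Crossed Claisen acylation of the lactone lithium enolate (C8 is the only acidic site) with a Weinreb amide, whose stable tetrahedral adduct prevents over-reaction; this brings in C15 and C16.

**Step 7**
Reactants: 11 (6S,11R)-4-acetyl-11-(dimethoxymethyl)-10,10-dimethyl-2-oxaspiro[5.5]undec-8-ene-3,7-dione
Product: 13 (6S,11R)-4-acetyl-11-(dimethoxymethyl)-10,10-dimethyl-2-oxaspiro[5.5]undeca-4,8-diene-3,7-dione, via selenide 12 (not isolated)
Conditions: PhSeCl, pyridine, CH2Cl2, 0 °C; then 30% H2O2, 0 °C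
Reagents that add atoms: none
Why: α-Selenenylation of the β-keto lactone and selenoxide syn-elimination, which can only take a C9 hydrogen, give the C8=C9 alkylidene; C10 is quaternary, so the doubly activated alkene cannot isomerise.

**Step 8**
Reactants: 14 ethyl chloroacetate
Product: 15 1-(chloromethyl)cyclopropan-1-ol
Conditions: EtMgBr (2.2 equiv), Ti(OiPr)4 (10 mol %), Et2O, 0 °C → rt; H2O
Reagents that add atoms: ethylmagnesium bromide, CC[Mg]Br
Why: Kulinkovich cyclopropanation: the titanacyclopropane formed from EtMgBr and Ti(OiPr)4 adds twice to the ester carbonyl and gives the cyclopropanol with the chloromethyl group intact.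

**Step 9**
Reactants: 13 (6S,11R)-4-acetyl-11-(dimethoxymethyl)-10,10-dimethyl-2-oxaspiro[5.5]undeca-4,8-diene-3,7-dione; 15 1-(chloromethyl)cyclopropan-1-ol
Product: 17 tricyclic diketone (8-acetyl-13-oxo spiro lactone; 5R,8S,9S,10S), via chloro diketone 16 (not isolated)
Conditions: 9-mesityl-10-methylacridinium tetrafluoroborate (5 mol %), 2,6-lutidine, MeCN, 450 nm LEDs, rt; then DBU (1.2 equiv), rt
Reagents that add atoms: none
Why: Proposed new method: a redox-neutral radical–polar crossover [4+2] annulation in which the excited acridinium oxidises the cyclopropanol (proton to lutidine) and ring opening gives the β-keto radical •CH2CH2C(O)CH2Cl, which adds to C9 of the doubly activated alkene anti to the bulky C5 branch of the spiro centre (C11 syn to the C1 carbonyl); the captodative C8 radical is reduced by the acridinyl radical to the β-keto-lactone enolate, and after DBU this enolate closes ring C by 6-exo-tet displacement of the α-keto chloride on the face that carries the side chain (allylic strain holds it pseudoaxial), giving the cis-fused ring with the acetyl group cis to H-9; the closest known chemistry is the photoredox ring-opening Giese addition of cyclopropanols combined with radical–polar crossover cyclisation of enolates onto alkyl halides.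

**Step 10**
Reactants: 17 tricyclic diketone (8-acetyl-13-oxo spiro lactone)
Product: 18 bridged ketol (17-nor, 13-hydroxy-15-oxo bicyclo[3.2.1]octane; 5R,8S,9S,10S,13S)
Conditions: KOt-Bu (0.3 equiv), t-BuOH/THF, 0 °C
Reagents that add atoms: none
Why: Intramolecular aldol addition under thermodynamic control: of the reversible enolate/ketone pairings only attack of the acetyl carbon C16 on the C13 ketone closes a five-membered ring (the alternatives give a norbornane or a ketol at the hindered, conjugated C1), by analogy with the closure of acetylcyclohexanones to bridged ketols; the bridge geometry fixes C13, and the hindered alkoxide avoids retro-Claisen loss of the acetyl group.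

**Step 11**
Reactants: 18 bridged ketol
Product: 19 enone (13-hydroxy-16-methylene-15-ketone; 5R,8S,9S,10S,13S)
Conditions: (CH2O)n, iPr2NH·CF3CO2H, THF, 65 °C
Reagents that add atoms: paraformaldehyde (as formaldehyde), C=O
Why: Mannich-type α-methylenation (iminium ion from formaldehyde and the secondary ammonium salt, then β-elimination of the amine) at C16, the only enolisable carbon left in the molecule.

**Step 12**
Reactants: 19 enone (13-hydroxy-16-methylene-15-ketone)
Product: 20 allylic alcohol (6-dimethyl acetal of the target; 15R)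
Conditions: Zn(BH4)2, Et2O/THF, −78 → −40 °C
Reagents that add atoms: none
Why: Chelation-controlled 1,2-reduction: zinc binds the C15 ketone together with the syn-oriented lactone carbonyl (β-keto lactone), which activates C15 over the isolated, hindered C1 enone, and hydride enters from the exo face of the bicyclo[3.2.1]octane (the endo face is covered by the C9–C11 bridge), giving the endo 15-OH.

**Step 13**
Reactants: 20 allylic alcohol (6-dimethyl acetal of the target)
Product: 21 CNP0521079.1 (target)
Conditions: pyridinium p-toluenesulfonate, acetone/H2O (10:1), 40 °C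
Reagents that add atoms: water, O
Why: Mild acid-catalysed acetal hydrolysis frees the C6 aldehyde; the lactone, the bridgehead tertiary alcohol and the hindered allylic alcohol tolerate the weak acid, and C5 is not epimerised under these conditions.

**Compound list**

1 | 4,4-dimethylcyclohexa-2,5-dien-1-one | CC1(C)C=CC(=O)C=C1 | starting material
2 | nitromethane | C[N+](=O)[O-] | starting material
3 | (S)-4,4-dimethyl-5-(nitromethyl)cyclohex-2-en-1-one | C1C(=O)C=CC(C)(C)[C@H]1C[N+](=O)[O-] | intermediate
4 | sodium nitronate of 3 (aci-nitro sodium salt, C5 unchanged) | C1C(=O)C=CC(C)(C)[C@H]1C=[N+]([O-])[O-].[Na+] | intermediate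
5 | (S)-5-(dimethoxymethyl)-4,4-dimethylcyclohex-2-en-1-one | C1C(=O)C=CC(C)(C)[C@H]1C(OC)OC | intermediate
6 | (5R,6Z)-5-(dimethoxymethyl)-6-(hydroxymethylidene)-4,4-dimethylcyclohex-2-en-1-one (enol of the 6-formyl ketone) | O/C=C1\C(=O)C=CC(C)(C)[C@H]1C(OC)OC | intermediate
7 | methyl acrylate | C=CC(=O)OC | starting material
8 | methyl 3-[(1S,6R)-6-(dimethoxymethyl)-1-formyl-5,5-dimethyl-2-oxocyclohex-3-en-1-yl]propanoate (formyl cis to the dimethoxymethyl group) | COC(=O)CC[C@]1(C=O)C(=O)C=CC(C)(C)[C@H]1C(OC)OC | intermediate
9 | methyl 3-[(1S,6R)-6-(dimethoxymethyl)-1-(hydroxymethyl)-5,5-dimethyl-2-oxocyclohex-3-en-1-yl]propanoate | COC(=O)CC[C@]1(CO)C(=O)C=CC(C)(C)[C@H]1C(OC)OC | intermediate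
10 | (6S,11R)-11-(dimethoxymethyl)-10,10-dimethyl-2-oxaspiro[5.5]undec-8-ene-3,7-dione | O=C1CC[C@]2(CO1)C(=O)C=CC(C)(C)[C@H]2C(OC)OC | intermediate
11 | (6S,11R)-4-acetyl-11-(dimethoxymethyl)-10,10-dimethyl-2-oxaspiro[5.5]undec-8-ene-3,7-dione (C4 epimers and enol) | CC(=O)C1C[C@]2(COC1=O)C(=O)C=CC(C)(C)[C@H]2C(OC)OC | intermediate
12 | (6S,11R)-4-acetyl-11-(dimethoxymethyl)-10,10-dimethyl-4-(phenylselanyl)-2-oxaspiro[5.5]undec-8-ene-3,7-dione (C4 epimers) | CC(=O)C1([Se]c3ccccc3)C[C@]2(COC1=O)C(=O)C=CC(C)(C)[C@H]2C(OC)OC | intermediate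
13 | (6S,11R)-4-acetyl-11-(dimethoxymethyl)-10,10-dimethyl-2-oxaspiro[5.5]undeca-4,8-diene-3,7-dione | CC(=O)C1=C[C@]2(COC1=O)C(=O)C=CC(C)(C)[C@H]2C(OC)OC | intermediate
14 | ethyl chloroacetate | CCOC(=O)CCl | starting material
15 | 1-(chloromethyl)cyclopropan-1-ol | OC1(CCl)CC1 | intermediate
16 | (5R,6S,11R)-4-acetyl-5-(4-chloro-3-oxobutyl)-11-(dimethoxymethyl)-10,10-dimethyl-2-oxaspiro[5.5]undec-8-ene-3,7-dione (C4 epimers; side chain syn to the C7 ketone of ring A) | CC(=O)C3[C@@H](CCC(=O)CCl)[C@]1(COC3=O)C(=O)C=CC(C)(C)[C@H]1C(OC)OC | intermediate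
17 | tricyclic diketone: ring A (4,4-dimethylcyclohex-2-en-1-one with CH(OMe)2 at C5) spiro-linked at C10 to the δ-lactone ring B (C10–C20H2–O–C7(=O)–C8–C9), which is cis-fused at C8–C9 to cyclohexan-13-one (ring C); C8 carries the acetyl group (C15, C16) cis to H-9; 5R,8S,9S,10S | CC(=O)[C@]23CC(=O)CC[C@H]2[C@]1(COC3=O)C(=O)C=CC(C)(C)[C@H]1C(OC)OC | intermediate
18 | bridged ketol: 17 with the C16–C13 bond closed (bicyclo[3.2.1]octane, bridgehead 13-OH, C15 ketone, C16H2); 5R,8S,9S,10S,13S | C1C(=O)[C@]23C[C@@]1(O)CC[C@H]2[C@]1(COC3=O)C(=O)C=CC(C)(C)[C@H]1C(OC)OC | intermediate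
19 | enone: 18 with an exocyclic methylene (C17) on C16; 5R,8S,9S,10S,13S | C=C1C(=O)[C@]23C[C@@]1(O)CC[C@H]2[C@]1(COC3=O)C(=O)C=CC(C)(C)[C@H]1C(OC)OC | intermediate
20 | allylic alcohol: 19 with the C15 ketone reduced to the 15R alcohol (OH endo, towards C9); 6-dimethyl acetal of the target | C=C1[C@@H](O)[C@]23C[C@@]1(O)CC[C@H]2[C@]1(COC3=O)C(=O)C=CC(C)(C)[C@H]1C(OC)OC | intermediate
21 | CNP0521079.1: 13,15-dihydroxy-1,6-dioxo-6,7-seco-ent-kaura-2,16-dien-7,20-olide (5R,8S,9S,10S,13S,15R) | C=C1[C@@H](O)[C@]23C[C@@]1(O)CC[C@H]2[C@]1(COC3=O)C(=O)C=CC(C)(C)[C@H]1C=O | target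

**Step count and risks**

Total step count: 13. Longest linear sequence: 12 (steps 1–7 and 9–13; step 8 makes the side fragment 15).

The three steps most likely to fail:

Step 4 builds a crowded quaternary centre next to the C5 branch and the gem-dimethyl carbon, and the product β-keto aldehyde can lose its formyl group under base. The fallback sets out from 6 and comes back at 10. Compound 6 is added to acrolein with Et3N, the faster classical acceptor for 2-formyl ketones, to give 3-[(1S,6R)-6-(dimethoxymethyl)-1-formyl-5,5-dimethyl-2-oxocyclohex-3-en-1-yl]propanal F1. Both aldehydes are reduced with NaBH4 at −78 °C to (5R,6S)-5-(dimethoxymethyl)-6-(hydroxymethyl)-6-(3-hydroxypropyl)-4,4-dimethylcyclohex-2-en-1-one F2. The lactone is then closed oxidatively with TEMPO/PhI(OAc)2, which oxidises the unhindered C7 alcohol and lactonises it onto the neopentyl C20 alcohol, giving 10.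

Step 9 is the proposed new reaction. The cyclopropanol may be hard to oxidise, the radical must attack a neopentyl β-carbon, and the facial choice at C9 and the cis ring closure are predicted, not known. The fallback uses known chemistry, sets out from 13 and comes back at 17. Commercial 1-(phenylsulfanyl)propan-2-one is methylenated ((CH2O)n, piperidinium acetate) to 3-(phenylsulfanyl)but-3-en-2-one F3 and silylated (TMSOTf, Et3N) to trimethyl{[3-(phenylsulfanyl)buta-1,3-dien-2-yl]oxy}silane F4. A sulfur-directed Diels–Alder reaction of F4 with 13 (toluene, 80 °C) joins the CH2 next to C–S to C9 and the CH2 next to C–O to C8 in one suprafacial step, giving the cis-fused 13-silyl enol ether adduct F5. Dilute HCl in THF at 0 °C frees the ketone as the 12-(phenylsulfanyl) ketone F6, and Zn/AcOH removes the sulfur to give 17.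

Step 12 must reduce one of two enones and set C15; the C1 enone may compete and the exo-face preference is an argument by analogy. The fallback sets out from 19 and comes back at 20 and makes no new compound. It replaces substrate (chelate) control by reagent control: Corey–Bakshi–Shibata reduction with the 2-methyl-CBS-oxazaborolidine enantiomer that matches the exo attack and catecholborane in toluene at −78 °C, which also favours the more accessible s-cis exocyclic enone.

**Further compounds**

F1 | step 4 | 3-[(1S,6R)-6-(dimethoxymethyl)-1-formyl-5,5-dimethyl-2-oxocyclohex-3-en-1-yl]propanal | O=CCC[C@]1(C=O)C(=O)C=CC(C)(C)[C@H]1C(OC)OC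
F2 | step 4 | (5R,6S)-5-(dimethoxymethyl)-6-(hydroxymethyl)-6-(3-hydroxypropyl)-4,4-dimethylcyclohex-2-en-1-one | OCCC[C@]1(CO)C(=O)C=CC(C)(C)[C@H]1C(OC)OC
F3 | step 9 | 3-(phenylsulfanyl)but-3-en-2-one | CC(=O)C(=C)Sc1ccccc1
F4 | step 9 | trimethyl{[3-(phenylsulfanyl)buta-1,3-dien-2-yl]oxy}silane | C=C(O[Si](C)(C)C)C(=C)Sc1ccccc1
F5 | step 9 | Diels–Alder adduct: 17 with ring C as the C12=C13 trimethylsilyl enol ether bearing 12-SPh | CC(=O)[C@]23CC(O[Si](C)(C)C)=C(Sc4ccccc4)C[C@H]2[C@]1(COC3=O)C(=O)C=CC(C)(C)[C@H]1C(OC)OC
F6 | step 9 | 12-(phenylsulfanyl) derivative of 17 (C12 epimers) | CC(=O)[C@]23CC(=O)C(Sc4ccccc4)C[C@H]2[C@]1(COC3=O)C(=O)C=CC(C)(C)[C@H]1C(OC)OC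
F0 | step 12 | none | none
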